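**Plan**

1. Retrosynthesis: one cut removes C3–C2′, C3′–O, O–C2″ and C3″–OO (homoadamantane bridge, 1,2-dioxepane, hydroperoxide) and leads to the 7-endo-prenyl trione 14 (7-epi-nemorosone constitution) plus two O2. Then C2′=C3′ and C1′–C2′ (two Wittig steps), then the three ring bonds C5–C6, C1–C8 and C3–C1′ of an adamantane, back to flat diprenyl benzophenone 2 and C5 enal 7.
2. Forward: a dearomatising Michael/E1cB/Michael/aldol sequence turns the arene into the bicyclo[3.3.1]nonane and then adamantanol 10. The C3–C1′ bond is temporary: it is made only to force benzoyl-bridgehead closure and an axial C7 arm, is cut by base-induced retro-aldol, and C1′ is grown into the prenyl group.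
3. The key step re-joins C3 to the same arm one carbon further out (C2′) and stitches in two O2, closing the homoadamantane and the dioxepane and placing the hydroperoxide.
4. Enabling feature: C3 is the central carbon of the enolisable C2/C4 diketone and lies directly under the axial C7 prenyl group. C2′ is 7-exo to C3, the C3′ peroxyl oxygen is 7-exo to C2″ of the C3 prenyl group, and C3′ and C3″ are tertiary carbons that relay the radical to O2.
5. Stereochemistry: C5 comes from a chiral ammonium ion pair in the first C–C bond; C1, C7 and C3 follow from the tether; C2′ and C2″ are set by the cage during the cascade.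

Key step: step 7

Numbering: the core is C1–C9 of a bicyclo[3.3.1]nonane-2,4,9-trione (C1 benzoyl, C5 prenyl, C8 CMe2). C1′/C2′/C3′ are the carbons of the C7 arm (CH2, CH bonded to C3, CMe2–O) and C1″/C2″/C3″ those of the C3 arm (CH2, CH–O, CMe2–OOH). Enolised diketones are drawn as the 2-oxo-4-hydroxy tautomer.

Assumption: the cinchonidinium-series phase-transfer catalyst is taken to give the C5 configuration drawn for 8–10; if the opposite sense is found, its cinchoninium pseudoenantiomer is used with no other change.

**Step 1**
Reactants: 1 2,4,6-trihydroxybenzophenone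
Product: 2 3,5-bis(3-methylbut-2-enyl)-2,4,6-trihydroxybenzophenone (clusiaphenone B)
Conditions: prenyl bromide (2.1 equiv), 5% aq. KOH, 0 °C to rt
Reagents that add atoms: prenyl bromide CC(C)=CCBr
Why: Twofold C-prenylation of the phloroglucinol phenoxide in water (Friedel–Crafts-type C-alkylation, with hydrogen bonding to oxygen suppressing O-alkylation) should be held at the symmetrical 3,5-dialkyl stage by stoichiometry, and no stereocentre is formed.

**Step 2**
Reactants: 3 2-bromo-3,3-diethoxyprop-1-ene
Product: 6 3-(diethoxymethyl)-2-methylbut-3-en-2-yl acetate, via vinyllithium 4 (not isolated), via lithium alkoxide 5 (not isolated)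
Conditions: n-BuLi, THF, −78 °C; acetone, −78 °C; Ac2O, −78 to 0 °C
Reagents that add atoms: acetone CC(C)=O; acetic anhydride CC(=O)OC(C)=O
Why: Bromine–lithium exchange gives the α-lithiated acrolein acetal (a masked acrolein α-anion), which adds 1,2 to acetone, and the tertiary lithium alkoxide is acetylated in the same flask, with no stereocentre formed.

**Step 3**
Reactants: 6 3-(diethoxymethyl)-2-methylbut-3-en-2-yl acetate
Product: 7 3-formyl-2-methylbut-3-en-2-yl acetate
Conditions: oxalic acid (cat.), wet SiO2, CH2Cl2, rt; used at once
Reagents that add atoms: water O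
Why: Mild acid-catalysed acetal hydrolysis should free the enal without ionising the tertiary acetate, because the conjugated aldehyde makes the allylic position electron-poor, and no stereocentre is formed.

**Step 4**
Reactants: 2 clusiaphenone B; 7 3-formyl-2-methylbut-3-en-2-yl acetate (1.3 equiv)
Product: 10 1-benzoyl-10-hydroxy-8,8-dimethyl-3,5-bis(3-methylbut-2-enyl)adamantane-2,4,9-trione, via dearomatised enal 8 (not isolated), via bicyclic aldehyde 9 (not isolated)
Conditions: 2,7-bis[O(9)-allylhydrocinchonidinium-N-methyl]naphthalene dibromide (25 mol%), CsOH·H2O (5 equiv), 4 Å MS, CH2Cl2, −50 to −20 °C; aq. NH4Cl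
Reagents that add atoms: none
Why: In this alkylative dearomatisation–annulation the ion-paired phenoxide adds through a prenylated ring carbon (C5) to the methylene of 7 (Michael addition), acetate leaves (E1cB) to give 8, the benzoyl-bearing carbon closes onto the CMe2 terminus (second Michael addition), and on neutralisation the C2/C4 enol of the neutral bicyclic aldehyde 9 traps the axial C7 formyl group beneath C3 by intramolecular aldol addition (the C7 epimers equilibrate through the aldehyde enol and only the axial one can close), so the chiral ammonium cation sets C5 in the first C–C bond and the tether then dictates C1, C7 and C3, while the low temperature should hold the 1-benzoyl (type A) connectivity against reversal toward the 3-benzoyl (type B) isomer.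

**Step 5**
Reactants: 10 adamantanol
Product: 13 7-endo-(2-oxoethyl) bicyclic trione, via potassium diketonate aldehyde 11 (not isolated), via enol ether 12 (not isolated)
Conditions: KHMDS (1.05 equiv), THF, −78 °C; Ph3P=CHOMe (2.5 equiv, from Ph3P(Cl)CH2OMe and KHMDS), −78 to 0 °C; then 1 M HCl, THF, rt
Reagents that add atoms: (methoxymethyl)triphenylphosphonium chloride COC[P+](c1ccccc1)(c1ccccc1)c1ccccc1.[Cl-]; water O
Why: Deprotonation of the carbinol triggers retro-aldol cleavage of the temporary C3–C1′ bond, because the potassium C2/C4 diketonate 11 is far more stable than the alkoxide and, unlike the neutral enol of step 4, does not re-close onto the aldehyde, so the freed axial C7 aldehyde should undergo Wittig methoxymethylenation faster than it epimerises, and acid hydrolysis of enol ether 12 then gives the one-carbon homologue with C7 untouched.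

**Step 6**
Reactants: 13 7-endo-(2-oxoethyl) bicyclic trione
Product: 14 7-endo-prenyl trione (7-epi-nemorosone constitution)
Conditions: Ph3P=CMe2 (3 equiv, from i-PrPPh3I and n-BuLi), THF, −78 to 0 °C; aq. NH4Cl
Reagents that add atoms: isopropyltriphenylphosphonium iodide CC(C)[P+](c1ccccc1)(c1ccccc1)c1ccccc1.[I-]
Why: Wittig olefination with the isopropylidene ylide turns the aldehyde into the prenyl terminus (the first equivalent only deprotonates the enol, whose diketonate is inert), and no stereocentre is formed or endangered because the aldehyde enolises through C1′ and not C7.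

**Step 7**
Reactants: 14 7-endo-prenyl trione (7-epi-nemorosone constitution)
Product: 17 target CNP0215795.1, via homoadamantyl peroxyl radical 15 (not isolated), via dioxepanyl peroxyl radical 16 (not isolated)
Conditions: Mn(OAc)3·2H2O (10 mol%), dry air (1 atm), AcOH, 23 °C, 0.005 M, dark; neutral work-up
Reagents that add atoms: dioxygen O=O
Why: Proposed new method: Mn(III) oxidises the C2–C4 enol of 14 to the C3-centred 1,3-dicarbonyl radical, which adds 7-exo-trig to C2′ of the axial C7 prenyl group directly beneath it (closing the homoadamantane); the tertiary C3′ radical takes up O2, peroxyl radical 15 closes the 1,2-dioxepane by 7-exo-trig addition to C2″ of the C3 prenyl group, the tertiary C3″ radical takes up a second O2, and peroxyl radical 16 is reduced to the hydroperoxide by Mn(II)/AcOH or by hydrogen transfer from the enol of the next molecule of 14, so that manganese turns over. The closest known reaction types are the Mn(III)-catalysed aerobic addition of 1,3-dicarbonyls to alkenes that gives cyclic peroxides, Mn(III)-mediated oxidative radical cyclisations of prenylated acylphloroglucinol enols, and peroxyl-radical cyclisation/second-oxygenation cascades of dienes; running all four events on one substrate is new. C3 is fixed by the cage because only the C7 arm can reach the endo face of the radical; C2′ is set by the alkene turning its CMe2 terminus toward the C6 methylene and away from the axial C8 methyl; C2″ is set by a chair-like seven-membered transition state with the CMe2 terminus pseudo-equatorial and pointing away from the cage, which places H-2″ cis to H-2′ on the dioxepane. The step needs C–C closure to outrun oxygen capture at C3 and the first peroxyl radical to cyclise before it is reduced; the pre-organised axial prenyl group, air in place of pure oxygen, low catalyst loading and high dilution are chosen to secure both.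

**Compound list**

1 | 2,4,6-trihydroxybenzophenone | O=C(c1ccccc1)c1c(O)cc(O)cc1O | starting material
2 | clusiaphenone B, 3,5-bis(3-methylbut-2-enyl)-2,4,6-trihydroxybenzophenone (achiral) | CC(C)=CCc1c(O)c(CC=C(C)C)c(O)c(C(=O)c2ccccc2)c1O | intermediate
3 | 2-bromo-3,3-diethoxyprop-1-ene (2-bromoacrolein diethyl acetal) | C=C(Br)C(OCC)OCC | starting material
4 | 1-(diethoxymethyl)ethenyllithium (not isolated) | [Li]C(=C)C(OCC)OCC | intermediate
5 | lithium 3-(diethoxymethyl)-2-methylbut-3-en-2-olate (not isolated) | [Li]OC(C)(C)C(=C)C(OCC)OCC | intermediate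
6 | 3-(diethoxymethyl)-2-methylbut-3-en-2-yl acetate | CC(=O)OC(C)(C)C(=C)C(OCC)OCC | intermediate
7 | 3-formyl-2-methylbut-3-en-2-yl acetate | CC(=O)OC(C)(C)C(=C)C=O | intermediate
8 | dearomatised enal, 2-benzoyl-6-(2-formyl-3-methylbut-2-enyl)-3,5-dihydroxy-4,6-diprenylcyclohexa-2,4-dienone, quaternary carbon configured as C5 of 14 (not isolated) | CC(C)=CC[C@@]1(CC(C=O)=C(C)C)C(=O)C(C(=O)c2ccccc2)=C(O)C(CC=C(C)C)=C1O | intermediate
9 | bicyclic aldehyde in its neutral enol form, 1-benzoyl-7-endo-formyl-4-hydroxy-8,8-dimethyl-3,5-diprenylbicyclo[3.3.1]non-3-ene-2,9-dione, formyl axial toward C3 (not isolated) | CC(C)=CC[C@]12C[C@H](C=O)C(C)(C)[C@](C(=O)c3ccccc3)(C(=O)C(CC=C(C)C)=C1O)C2=O | intermediate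
10 | adamantanol, 1-benzoyl-10-hydroxy-8,8-dimethyl-3,5-diprenyladamantane-2,4,9-trione; hydroxyl drawn on the C6 side, either carbinol epimer serves because the centre is cleared in step 5 | CC(C)=CC[C@]12C[C@@H]3[C@H](O)[C@](CC=C(C)C)(C1=O)C(=O)[C@](C(=O)c4ccccc4)(C2=O)C3(C)C | intermediate
11 | potassium diketonate aldehyde, potassium C2/C4 enolate of the ring-opened 7-endo-formyl bicyclic trione (not isolated) | CC(C)=CC[C@]12C[C@H](C=O)C(C)(C)[C@](C(=O)c3ccccc3)(C(=O)C(CC=C(C)C)=C1[O-])C2=O.[K+] | intermediate
12 | enol ether, 7-endo-(2-methoxyethenyl) analogue of 14, E/Z mixture, neutral form after acidification (not isolated) | CC(C)=CC[C@]12C[C@H](C=COC)C(C)(C)[C@](C(=O)c3ccccc3)(C(=O)C(CC=C(C)C)=C1O)C2=O | intermediate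
13 | 1-benzoyl-4-hydroxy-8,8-dimethyl-7-endo-(2-oxoethyl)-3,5-diprenylbicyclo[3.3.1]non-3-ene-2,9-dione (may rest in part as its ring-closed aldol) | CC(C)=CC[C@]12C[C@H](CC=O)C(C)(C)[C@](C(=O)c3ccccc3)(C(=O)C(CC=C(C)C)=C1O)C2=O | intermediate
14 | 7-endo-prenyl trione with the constitution and relative configuration of 7-epi-nemorosone, 1-benzoyl-4-hydroxy-8,8-dimethyl-3,5,7-triprenylbicyclo[3.3.1]non-3-ene-2,9-dione, C7 prenyl axial (endo to C3), (1S,5S,7S) for the tautomer drawn | CC(C)=CC[C@]12C[C@H](CC=C(C)C)C(C)(C)[C@](C(=O)c3ccccc3)(C(=O)C(CC=C(C)C)=C1O)C2=O | intermediate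
15 | homoadamantyl peroxyl radical: C3–C2′ bond closed, C3′ carrying O–O• (not isolated) | CC(C)=CC[C@]12C[C@@H]3C[C@H](C(C)(C)O[O])[C@](CC=C(C)C)(C1=O)C(=O)[C@](C(=O)c4ccccc4)(C2=O)C3(C)C | intermediate
16 | dioxepanyl peroxyl radical: dioxepane closed, C3″ carrying O–O• (not isolated) | CC(C)=CC[C@]12C[C@@H]3C[C@@H]4C(C)(C)OO[C@H](C(C)(C)O[O])C[C@@]4(C1=O)C(=O)[C@](C(=O)c1ccccc1)(C2=O)C3(C)C | intermediate
17 | CNP0215795.1: homoadamantane trione with C1 benzoyl, C5 prenyl, 1,2-dioxepane fused on C3–C2′, and 2-hydroperoxypropan-2-yl on C2″ | CC(C)=CC[C@]12C[C@@H]3C[C@@H]4C(C)(C)OO[C@H](C(C)(C)OO)C[C@@]4(C1=O)C(=O)[C@](C(=O)c1ccccc1)(C2=O)C3(C)C | target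

**Step count and risks**

Total steps: 7. Longest linear sequence: 6 (steps 2, 3, 4, 5, 6, 7, from 3).

Steps most likely to fail:

Step 7. Oxygen may capture the C3 radical before the C–C closure, or the first peroxyl radical may be reduced (or may add to a C2/C4 carbonyl) before it closes the dioxepane. The fallback separates carbon–carbon from carbon–oxygen bond formation with known reaction types. It sets out from 14: anaerobic oxidative radical cyclisation with Mn(OAc)3/Cu(OAc)2 in degassed AcOH closes C3–C2′, and Cu(II) oxidises the tertiary radical to the 1,1-disubstituted alkene, giving isopropenyl homoadamantane F1. A Mukaiyama-type Co(acac)2/Et3SiH/O2 silylperoxidation then transfers a hydrogen atom selectively to the isopropenyl methylene (the less hindered alkene), regenerating the C3′ radical in the absence of the enol, and the oxygenation/7-exo peroxyl cyclisation/oxygenation sequence ends in triethylsilyl peroxide F2. Buffered fluoride (TBAF/AcOH, THF, 0 °C; base is avoided because the non-enolisable trione is open to retro-Claisen cleavage) removes the silyl group and the route is rejoined at 17.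

Step 4. The ion pair may discriminate poorly between the two faces of the phenoxide in the first alkylation, or closure may leak through the second prenylated carbon. The fallback sets out from 2 and 7: the annulation is run without a chiral catalyst (LiHMDS, THF, 0 °C; aq. NH4Cl) to give racemic adamantanol F3, which is resolved by preparative chromatography on a chiral stationary phase (SFC), and the route is rejoined at 10.

Step 5. The liberated, hindered C7 aldehyde may epimerise under the basic ylide or fail to olefinate, and the acidic hydrolysis may trigger cyclisation of the enol onto a prenyl group. The fallback sets out from 10 and uses known organometallic chemistry. Deprotonation and retro-aldol opening with LiHMDS, followed by the weakly basic vinylcerium reagent (CH2=CHMgBr/CeCl3, THF, −78 °C), gives allylic alcohol F4. Acetylation (Ac2O, DMAP, pyridine) gives bis-acetate F5, in which the enol acetate blocks C3 as a nucleophile toward the π-allyl intermediate. Pd(PPh3)4/HCO2NH4 reduction with hydride delivery to the internal allyl terminus gives 7-endo-allyl enol acetate F6, and methanolysis of the enol acetate (K2CO3, MeOH) gives 7-endo-allyl trione F7. Cross-metathesis with 2-methyl-2-butene (second-generation Ru–NHC catalyst, CH2Cl2, 40 °C) rejoins the route at 14, bypassing 13 and step 6.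

**Further compounds**

F1 | step 7 | isopropenyl homoadamantane: C3–C2′ closed, C2′ carrying prop-1-en-2-yl, C3 prenyl intact | CC(C)=CC[C@]12C[C@@H]3C[C@H](C(C)=C)[C@](CC=C(C)C)(C1=O)C(=O)[C@](C(=O)c4ccccc4)(C2=O)C3(C)C
F2 | step 7 | triethylsilyl peroxide of 17 (C3″–O–O–SiEt3) | CC(C)=CC[C@]12C[C@@H]3C[C@@H]4C(C)(C)OO[C@H](C(C)(C)OO[Si](CC)(CC)CC)C[C@@]4(C1=O)C(=O)[C@](C(=O)c1ccccc1)(C2=O)C3(C)C
F3 | step 4 | racemic adamantanol (1:1 mixture of 10 and its enantiomer) | CC(C)=CC[C@]12C[C@@H]3[C@H](O)[C@](CC=C(C)C)(C1=O)C(=O)[C@](C(=O)c4ccccc4)(C2=O)C3(C)C.CC(C)=CC[C@@]12C[C@H]3[C@@H](O)[C@@](CC=C(C)C)(C1=O)C(=O)[C@@](C(=O)c4ccccc4)(C2=O)C3(C)C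
F4 | step 5 | allylic alcohol, 7-endo-(1-hydroxyprop-2-enyl) analogue of 14, carbinol epimers | CC(C)=CC[C@]12C[C@H](C(O)C=C)C(C)(C)[C@](C(=O)c3ccccc3)(C(=O)C(CC=C(C)C)=C1O)C2=O
F5 | step 5 | bis-acetate of F4 (allylic acetate and C4 enol acetate; the enol acetate regioisomer converges) | CC(C)=CC[C@]12C[C@H](C(OC(C)=O)C=C)C(C)(C)[C@](C(=O)c3ccccc3)(C(=O)C(CC=C(C)C)=C1OC(C)=O)C2=O
F6 | step 5 | 7-endo-allyl enol acetate, C4 enol acetate of F7 | CC(C)=CC[C@]12C[C@H](CC=C)C(C)(C)[C@](C(=O)c3ccccc3)(C(=O)C(CC=C(C)C)=C1OC(C)=O)C2=O
F7 | step 5 | 7-endo-allyl trione, 7-(prop-2-enyl) analogue of 14 | CC(C)=CC[C@]12C[C@H](CC=C)C(C)(C)[C@](C(=O)c3ccccc3)(C(=O)C(CC=C(C)C)=C1O)C2=O
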